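**Retrosynthetic overview**
- The target is a (2S)-flavanone carrying a threo (7R,8R) arylglycerol ether. The last steps are only deprotections: acetonide hydrolysis, then hydrogenolysis of three benzyl ethers.
- C2–aryl bond and C2 stereocentre: catalytic asymmetric conjugate (Michael-type) addition of the ring B arylboronic acid to 5,7-bis(benzyloxy)chromone.
- Key C7–C8 bond and both side-chain stereocentres: intermolecular Evans boron syn-aldol of an (aryloxy)acetyl oxazolidinone with 4-(benzyloxy)benzaldehyde, then reduction to the 1,3-diol.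
- Ring order: all benzene rings are bought. The temporary 1,3-dioxane (acetonide) is closed first on the aldol-derived diol. Pyranone ring C is closed in the chromone branch before the coupling, and no ring is formed afterwards.

Assumption: the SMILES is read as 2S in ring C and 7R,8R (threo) in the side chain (C7 = benzylic carbinol carbon, C8 = aryloxy-bearing carbon, C9 = CH2OH); the five starting materials are taken as catalogue chemicals.

**Route**

Step 1
Reactants: 1 4-bromo-2,6-dimethoxyphenol; 2 ethyl bromoacetate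
Product: 3 ethyl 2-(4-bromo-2,6-dimethoxyphenoxy)acetate
Conditions: K2CO3, acetone, reflux
Reagents that add atoms: none
Why: Williamson ether synthesis, in which the phenoxide displaces bromide from the activated α-bromo ester by SN2; no stereocentre is involved.

Step 2
Reactants: 3 ethyl 2-(4-bromo-2,6-dimethoxyphenoxy)acetate
Product: 5 2-(4-bromo-2,6-dimethoxyphenoxy)acetic acid, via lithium carboxylate 4 (not isolated)
Conditions: LiOH·H2O, THF/H2O (3:1), rt; then 1 M HCl to pH 2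
Reagents that add atoms: lithium hydroxide, [Li+].[OH-]
Why: Ester saponification, in which hydroxide attacks only the ethyl ester (aryl bromide and aryl ethers are inert) and acidification of the carboxylate liberates the acid.

Step 3
Reactants: 5 2-(4-bromo-2,6-dimethoxyphenoxy)acetic acid; 6 (S)-4-benzyl-1,3-oxazolidin-2-one
Product: 8 (4S)-4-benzyl-3-[2-(4-bromo-2,6-dimethoxyphenoxy)acetyl]-1,3-oxazolidin-2-one, via mixed pivalic anhydride 7 (not isolated)
Conditions: t-BuCOCl, Et3N, THF, −20 °C; then 6, LiCl, −20 °C to rt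
Reagents that add atoms: none
Why: N-acylation of the oxazolidinone through a mixed pivalic anhydride, the carbamate nitrogen attacking the unhindered aryloxyacetyl carbonyl and not the pivaloyl one; the auxiliary stereocentre is untouched.

Step 4
Reactants: 8 (4S)-4-benzyl-3-[2-(4-bromo-2,6-dimethoxyphenoxy)acetyl]-1,3-oxazolidin-2-one; 9 4-(benzyloxy)benzaldehyde
Product: 12 (4S)-4-benzyl-3-[(2S,3R)-3-[4-(benzyloxy)phenyl]-2-(4-bromo-2,6-dimethoxyphenoxy)-3-hydroxypropanoyl]-1,3-oxazolidin-2-one, via Z-dibutylboron enolate 10 (not isolated), via dibutylboron aldolate 11 (not isolated)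
Conditions: n-Bu2BOTf, i-Pr2NEt, CH2Cl2, −78 to 0 °C; 9, −78 to 0 °C; pH 7 phosphate buffer, MeOH, 30% H2O2, 0 °C
Reagents that add atoms: none
Why: Evans boron syn-aldol reaction, in which the Z-boron enolate adds to the aldehyde through a chair Zimmerman–Traxler transition state on the face opposite the benzyl group of the (S)-auxiliary, forming the C7–C8 bond and setting both new centres as 2S,3R (syn, the threo 7R,8R array of the target).

Step 5
Reactants: 12 (4S)-4-benzyl-3-[(2S,3R)-3-[4-(benzyloxy)phenyl]-2-(4-bromo-2,6-dimethoxyphenoxy)-3-hydroxypropanoyl]-1,3-oxazolidin-2-one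
Product: 13 (1R,2R)-1-[4-(benzyloxy)phenyl]-2-(4-bromo-2,6-dimethoxyphenoxy)propane-1,3-diol
Conditions: NaBH4, THF/H2O (4:1), 0 °C to rt
Reagents that add atoms: none
Why: Reductive cleavage of the N-acyl oxazolidinone, borohydride attacking the exocyclic imide carbonyl and reducing it to the primary alcohol without touching C7 or C8 (the C8 descriptor changes from S to R only because the CIP ranking changes), with the auxiliary recovered.

Step 6
Reactants: 13 (1R,2R)-1-[4-(benzyloxy)phenyl]-2-(4-bromo-2,6-dimethoxyphenoxy)propane-1,3-diol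
Product: 14 (4R,5R)-4-[4-(benzyloxy)phenyl]-5-(4-bromo-2,6-dimethoxyphenoxy)-2,2-dimethyl-1,3-dioxane
Conditions: Me2C(OMe)2, PPTS (10 mol %), CH2Cl2, rt
Reagents that add atoms: 2,2-dimethoxypropane, COC(C)(C)OC
Why: Acid-catalysed transacetalisation (acetonide formation) closes the 1,3-diol to a 1,3-dioxane with aryl and aryloxy groups cis, masking both hydroxyls for the organolithium and palladium steps without affecting the stereocentres.

Step 7
Reactants: 14 (4R,5R)-4-[4-(benzyloxy)phenyl]-5-(4-bromo-2,6-dimethoxyphenoxy)-2,2-dimethyl-1,3-dioxane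
Product: 17 [4-({(4R,5R)-4-[4-(benzyloxy)phenyl]-2,2-dimethyl-1,3-dioxan-5-yl}oxy)-3,5-dimethoxyphenyl]boronic acid, via aryllithium 15 (not isolated), via lithium triisopropoxyborate 16 (not isolated)
Conditions: B(OiPr)3 (1.5 equiv), n-BuLi (1.2 equiv), THF, −78 °C, then to 0 °C; sat. aq NH4Cl
Reagents that add atoms: triisopropyl borate, CC(C)OB(OC(C)C)OC(C)C; water, O
Why: Bromine–lithium exchange followed by electrophilic borylation, the exchange at −78 °C being far faster than any deprotonation and the aryllithium being trapped at once by the borate already present; mild hydrolysis of the ate complex gives the boronic acid with the acetonide intact.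

Step 8
Reactants: 18 2',4',6'-trihydroxyacetophenone
Product: 19 1-[2,4-bis(benzyloxy)-6-hydroxyphenyl]ethan-1-one
Conditions: BnBr (2.1 equiv), K2CO3 (2.2 equiv), DMF, rt
Reagents that add atoms: benzyl bromide, BrCc1ccccc1
Why: Williamson O-benzylation, in which two phenoxides are alkylated while the remaining ortho-hydroxyl, held in a strong hydrogen bond to the ketone, stays free under carbonate conditions.

Step 9
Reactants: 19 1-[2,4-bis(benzyloxy)-6-hydroxyphenyl]ethan-1-one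
Product: 20 (E)-1-[2,4-bis(benzyloxy)-6-hydroxyphenyl]-3-(dimethylamino)prop-2-en-1-one
Conditions: Me2NCH(OMe)2, toluene, 100 °C
Reagents that add atoms: N,N-dimethylformamide dimethyl acetal, COC(OC)N(C)C
Why: Aminomethylenation of the methyl ketone with the formamide acetal (an aldol-type condensation) gives the E-enaminone that carries the future C2 of ring C.

Step 10
Reactants: 20 (E)-1-[2,4-bis(benzyloxy)-6-hydroxyphenyl]-3-(dimethylamino)prop-2-en-1-one
Product: 21 5,7-bis(benzyloxy)-4H-chromen-4-one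
Conditions: conc. aq HCl, CH2Cl2, rt
Reagents that add atoms: none
Why: Acid-promoted addition–elimination cyclisation, the phenol adding in conjugate fashion to the protonated enaminone and dimethylamine being expelled to close pyranone ring C.

Step 11
Reactants: 17 [4-({(4R,5R)-4-[4-(benzyloxy)phenyl]-2,2-dimethyl-1,3-dioxan-5-yl}oxy)-3,5-dimethoxyphenyl]boronic acid; 21 5,7-bis(benzyloxy)-4H-chromen-4-one (1.5 equiv, excess recovered)
Product: 22 (2S)-5,7-bis(benzyloxy)-2-[4-({(4R,5R)-4-[4-(benzyloxy)phenyl]-2,2-dimethyl-1,3-dioxan-5-yl}oxy)-3,5-dimethoxyphenyl]-2,3-dihydro-4H-chromen-4-one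
Conditions: Pd(OCOCF3)2 (10 mol %), (R)-t-BuPyOx [(R)-4-tert-butyl-2-(pyridin-2-yl)-4,5-dihydrooxazole] (12 mol %), NH4PF6 (30 mol %), H2O (5 equiv), ClCH2CH2Cl, 50 °C
Reagents that add atoms: none
Why: Asymmetric conjugate (Michael-type 1,4-) addition of an arylboronic acid catalysed by a cationic divalent-palladium pyridine-oxazoline complex, in which transmetalation, enantio-determining aryl insertion into the C2=C3 bond on the face left open by the tert-butyl group, and protonolysis of the palladium enolate set C2 as S with the (R)-ligand (assigned as the mirror image of the (S)-ligand/(R)-product sense known for cyclic enones); C7 and C8 are remote and unaffected.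

Step 12
Reactants: 22 (2S)-5,7-bis(benzyloxy)-2-[4-({(4R,5R)-4-[4-(benzyloxy)phenyl]-2,2-dimethyl-1,3-dioxan-5-yl}oxy)-3,5-dimethoxyphenyl]-2,3-dihydro-4H-chromen-4-one
Product: 23 (2S)-5,7-bis(benzyloxy)-2-[4-({(1R,2R)-1-[4-(benzyloxy)phenyl]-1,3-dihydroxypropan-2-yl}oxy)-3,5-dimethoxyphenyl]-2,3-dihydro-4H-chromen-4-one
Conditions: AcOH/THF/H2O (3:1:1), 45 °C
Reagents that add atoms: none
Why: Mild acetal hydrolysis, aqueous acetic acid cleaving the isopropylidene acetal at the acetal carbon only, so the C7–O and C9–O bonds and the configuration are retained while benzyl ethers and the flavanone survive.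

Step 13
Reactants: 23 (2S)-5,7-bis(benzyloxy)-2-[4-({(1R,2R)-1-[4-(benzyloxy)phenyl]-1,3-dihydroxypropan-2-yl}oxy)-3,5-dimethoxyphenyl]-2,3-dihydro-4H-chromen-4-one
Product: 24 (2S)-2-[4-({(1R,2R)-1,3-dihydroxy-1-(4-hydroxyphenyl)propan-2-yl}oxy)-3,5-dimethoxyphenyl]-5,7-dihydroxy-2,3-dihydro-4H-chromen-4-one (CNP0263993.1)
Conditions: H2 (1 atm), 10% Pd/C, EtOAc/THF (1:1), rt
Reagents that add atoms: none
Why: Catalytic hydrogenolysis, the three aryl benzyl ethers being cleaved over Pd/C at 1 atm in a neutral aprotic medium much faster than the secondary benzylic C7–OH or the C2–O1 bond, and the absence of base avoiding ring-opening racemisation at C2.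

**Compound list**

1 | 4-bromo-2,6-dimethoxyphenol | COc1cc(Br)cc(OC)c1O | starting material
2 | ethyl bromoacetate | CCOC(=O)CBr | starting material
3 | ethyl 2-(4-bromo-2,6-dimethoxyphenoxy)acetate | CCOC(=O)COc1c(OC)cc(Br)cc1OC | intermediate
4 | lithium 2-(4-bromo-2,6-dimethoxyphenoxy)acetate | [Li+].[O-]C(=O)COc1c(OC)cc(Br)cc1OC | intermediate
5 | 2-(4-bromo-2,6-dimethoxyphenoxy)acetic acid | OC(=O)COc1c(OC)cc(Br)cc1OC | intermediate
6 | (S)-4-benzyl-1,3-oxazolidin-2-one | O=C1N[C@@H](Cc2ccccc2)CO1 | starting material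
7 | 2-(4-bromo-2,6-dimethoxyphenoxy)acetic pivalic anhydride | CC(C)(C)C(=O)OC(=O)COc1c(OC)cc(Br)cc1OC | intermediate
8 | (4S)-4-benzyl-3-[2-(4-bromo-2,6-dimethoxyphenoxy)acetyl]-1,3-oxazolidin-2-one | O=C(COc1c(OC)cc(Br)cc1OC)N1[C@@H](Cc2ccccc2)COC1=O | intermediate
9 | 4-(benzyloxy)benzaldehyde | O=Cc1ccc(OCc2ccccc2)cc1 | starting material
10 | (Z)-1-[(4S)-4-benzyl-2-oxo-1,3-oxazolidin-3-yl]-2-(4-bromo-2,6-dimethoxyphenoxy)ethenyl dibutylborinate (boron enolate of 8) | CCCCB(CCCC)O/C(=C\Oc1c(OC)cc(Br)cc1OC)N1[C@@H](Cc2ccccc2)COC1=O | intermediate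
11 | O-dibutylboryl aldolate of 12 [(1R,2S)-configured dibutylborinate] | O=C(N1[C@@H](Cc2ccccc2)COC1=O)[C@@H](Oc1c(OC)cc(Br)cc1OC)[C@H](OB(CCCC)CCCC)c1ccc(OCc2ccccc2)cc1 | intermediate
12 | (4S)-4-benzyl-3-[(2S,3R)-3-[4-(benzyloxy)phenyl]-2-(4-bromo-2,6-dimethoxyphenoxy)-3-hydroxypropanoyl]-1,3-oxazolidin-2-one | O=C(N1[C@@H](Cc2ccccc2)COC1=O)[C@@H](Oc1c(OC)cc(Br)cc1OC)[C@H](O)c1ccc(OCc2ccccc2)cc1 | intermediate
13 | (1R,2R)-1-[4-(benzyloxy)phenyl]-2-(4-bromo-2,6-dimethoxyphenoxy)propane-1,3-diol | OC[C@@H](Oc1c(OC)cc(Br)cc1OC)[C@H](O)c1ccc(OCc2ccccc2)cc1 | intermediate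
14 | (4R,5R)-4-[4-(benzyloxy)phenyl]-5-(4-bromo-2,6-dimethoxyphenoxy)-2,2-dimethyl-1,3-dioxane | CC1(C)OC[C@@H](Oc2c(OC)cc(Br)cc2OC)[C@@H](c2ccc(OCc3ccccc3)cc2)O1 | intermediate
15 | [4-({(4R,5R)-4-[4-(benzyloxy)phenyl]-2,2-dimethyl-1,3-dioxan-5-yl}oxy)-3,5-dimethoxyphenyl]lithium | CC1(C)OC[C@@H](Oc2c(OC)cc([Li])cc2OC)[C@@H](c2ccc(OCc3ccccc3)cc2)O1 | intermediate
16 | lithium [4-({(4R,5R)-4-[4-(benzyloxy)phenyl]-2,2-dimethyl-1,3-dioxan-5-yl}oxy)-3,5-dimethoxyphenyl]tri(propan-2-yloxy)borate | [Li+].CC1(C)OC[C@@H](Oc2c(OC)cc([B-](OC(C)C)(OC(C)C)OC(C)C)cc2OC)[C@@H](c2ccc(OCc3ccccc3)cc2)O1 | intermediate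
17 | [4-({(4R,5R)-4-[4-(benzyloxy)phenyl]-2,2-dimethyl-1,3-dioxan-5-yl}oxy)-3,5-dimethoxyphenyl]boronic acid | CC1(C)OC[C@@H](Oc2c(OC)cc(B(O)O)cc2OC)[C@@H](c2ccc(OCc3ccccc3)cc2)O1 | intermediate
18 | 2',4',6'-trihydroxyacetophenone | CC(=O)c1c(O)cc(O)cc1O | starting material
19 | 1-[2,4-bis(benzyloxy)-6-hydroxyphenyl]ethan-1-one | CC(=O)c1c(O)cc(OCc2ccccc2)cc1OCc1ccccc1 | intermediate
20 | (E)-1-[2,4-bis(benzyloxy)-6-hydroxyphenyl]-3-(dimethylamino)prop-2-en-1-one | CN(C)/C=C/C(=O)c1c(O)cc(OCc2ccccc2)cc1OCc1ccccc1 | intermediate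
21 | 5,7-bis(benzyloxy)-4H-chromen-4-one | O=c1ccoc2cc(OCc3ccccc3)cc(OCc3ccccc3)c12 | intermediate
22 | (2S)-5,7-bis(benzyloxy)-2-[4-({(4R,5R)-4-[4-(benzyloxy)phenyl]-2,2-dimethyl-1,3-dioxan-5-yl}oxy)-3,5-dimethoxyphenyl]-2,3-dihydro-4H-chromen-4-one | COc1cc([C@@H]2CC(=O)c3c(OCc4ccccc4)cc(OCc4ccccc4)cc3O2)cc(OC)c1O[C@@H]1COC(C)(C)O[C@@H]1c1ccc(OCc2ccccc2)cc1 | intermediate
23 | (2S)-5,7-bis(benzyloxy)-2-[4-({(1R,2R)-1-[4-(benzyloxy)phenyl]-1,3-dihydroxypropan-2-yl}oxy)-3,5-dimethoxyphenyl]-2,3-dihydro-4H-chromen-4-one | COc1cc([C@@H]2CC(=O)c3c(OCc4ccccc4)cc(OCc4ccccc4)cc3O2)cc(OC)c1O[C@H](CO)[C@H](O)c1ccc(OCc2ccccc2)cc1 | intermediate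
24 | (2S)-2-[4-({(1R,2R)-1,3-dihydroxy-1-(4-hydroxyphenyl)propan-2-yl}oxy)-3,5-dimethoxyphenyl]-5,7-dihydroxy-2,3-dihydro-4H-chromen-4-one | COc1cc([C@@H]2CC(=O)c3c(O)cc(O)cc3O2)cc(OC)c1O[C@H](CO)[C@H](O)c1ccc(O)cc1 | target

**Step count**
Total: 13 steps. Longest linear sequence: 10 steps (steps 1–7 and 11–13, from 1); the chromone branch (steps 8–10) is 3 steps.

**Three steps most likely to fail**

Step 11 (asymmetric conjugate addition). The chromone is deactivated by two alkoxy groups, the boronic acid is elaborate and electron-rich (protodeboronation), and the C2 configuration rests on catalyst control, so it should be confirmed by CD on 24. Any acetonide lost under the weakly acidic conditions is harmless because it gives 23 directly. Fallback: set out from bromide 14 and acetophenone 19. Bromine–lithium exchange on 14 (n-BuLi, THF, −78 °C) and a DMF quench give the aldehyde 4-({(4R,5R)-4-[4-(benzyloxy)phenyl]-2,2-dimethyl-1,3-dioxan-5-yl}oxy)-3,5-dimethoxybenzaldehyde F1. Claisen–Schmidt aldol condensation of this aldehyde with 19 (KOH, EtOH/THF, rt) gives the chalcone (E)-1-[2,4-bis(benzyloxy)-6-hydroxyphenyl]-3-[4-({(4R,5R)-4-[4-(benzyloxy)phenyl]-2,2-dimethyl-1,3-dioxan-5-yl}oxy)-3,5-dimethoxyphenyl]prop-2-en-1-one F2. Oxa-Michael cyclisation (NaOAc, EtOH, reflux) then gives 22 together with its C2 epimer, the (2R)-flavanone F3. The two diastereomers are separated by preparative HPLC on an amylose tris(3,5-dimethylphenylcarbamate) phase, the (2R) isomer is recycled by re-equilibration under the same NaOAc conditions, and the route is rejoined at 22.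

Step 4 (Evans aldol). The bulky, chelating 2,6-dimethoxyphenoxy group may slow enolisation or erode the syn selectivity, and the electron-rich aldehyde is a modest electrophile. Fallback: set out from ester 3. Crossed Claisen condensation of its lithium enolate with 4-(benzyloxy)benzoyl chloride (LiN(SiMe3)2, 2.2 equiv, THF, −78 °C) gives the racemic keto ester ethyl 3-[4-(benzyloxy)phenyl]-2-(4-bromo-2,6-dimethoxyphenoxy)-3-oxopropanoate F4. Asymmetric transfer hydrogenation with dynamic kinetic resolution (RuCl[(S,S)-TsDPEN](p-cymene), HCO2H/Et3N 5:2, DMF, 30 °C) is expected to give the syn hydroxy ester ethyl (2S,3R)-3-[4-(benzyloxy)phenyl]-2-(4-bromo-2,6-dimethoxyphenoxy)-3-hydroxypropanoate F5, because the α-centre epimerises faster than the ketone is reduced and the (S,S)-catalyst delivers hydride to the face giving 3R. Reduction of the ester (LiBH4, THF, 0 °C) rejoins the route at diol 13.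

Step 7 (boronic acid). The free, electron-rich boronic acid may be hard to obtain pure (boroxine mixtures, protodeboronation on silica). Fallback: set out from bromide 14. Miyaura borylation (bis(pinacolato)diboron, PdCl2(dppf), KOAc, dioxane, 85 °C) gives the chromatographable pinacol boronate 2-[4-({(4R,5R)-4-[4-(benzyloxy)phenyl]-2,2-dimethyl-1,3-dioxan-5-yl}oxy)-3,5-dimethoxyphenyl]-4,4,5,5-tetramethyl-1,3,2-dioxaborolane F6. Oxidative cleavage of the pinacol ester (NaIO4, NH4OAc, acetone/H2O, rt) rejoins the route at boronic acid 17.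

**Further compounds**

F1 | step 11 | 4-({(4R,5R)-4-[4-(benzyloxy)phenyl]-2,2-dimethyl-1,3-dioxan-5-yl}oxy)-3,5-dimethoxybenzaldehyde | CC1(C)OC[C@@H](Oc2c(OC)cc(C=O)cc2OC)[C@@H](c2ccc(OCc3ccccc3)cc2)O1
F2 | step 11 | (E)-1-[2,4-bis(benzyloxy)-6-hydroxyphenyl]-3-[4-({(4R,5R)-4-[4-(benzyloxy)phenyl]-2,2-dimethyl-1,3-dioxan-5-yl}oxy)-3,5-dimethoxyphenyl]prop-2-en-1-one | CC1(C)OC[C@@H](Oc2c(OC)cc(/C=C/C(=O)c3c(O)cc(OCc4ccccc4)cc3OCc3ccccc3)cc2OC)[C@@H](c2ccc(OCc3ccccc3)cc2)O1
F3 | step 11 | (2R)-5,7-bis(benzyloxy)-2-[4-({(4R,5R)-4-[4-(benzyloxy)phenyl]-2,2-dimethyl-1,3-dioxan-5-yl}oxy)-3,5-dimethoxyphenyl]-2,3-dihydro-4H-chromen-4-one | COc1cc([C@H]2CC(=O)c3c(OCc4ccccc4)cc(OCc4ccccc4)cc3O2)cc(OC)c1O[C@@H]1COC(C)(C)O[C@@H]1c1ccc(OCc2ccccc2)cc1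
F4 | step 4 | ethyl 3-[4-(benzyloxy)phenyl]-2-(4-bromo-2,6-dimethoxyphenoxy)-3-oxopropanoate (racemic) | CCOC(=O)C(Oc1c(OC)cc(Br)cc1OC)C(=O)c1ccc(OCc2ccccc2)cc1
F5 | step 4 | ethyl (2S,3R)-3-[4-(benzyloxy)phenyl]-2-(4-bromo-2,6-dimethoxyphenoxy)-3-hydroxypropanoate | CCOC(=O)[C@@H](Oc1c(OC)cc(Br)cc1OC)[C@H](O)c1ccc(OCc2ccccc2)cc1
F6 | step 7 | 2-[4-({(4R,5R)-4-[4-(benzyloxy)phenyl]-2,2-dimethyl-1,3-dioxan-5-yl}oxy)-3,5-dimethoxyphenyl]-4,4,5,5-tetramethyl-1,3,2-dioxaborolane | CC1(C)OC[C@@H](Oc2c(OC)cc(B3OC(C)(C)C(C)(C)O3)cc2OC)[C@@H](c2ccc(OCc3ccccc3)cc2)O1
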